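**Strategy**

Everything rests on a [3+3] disconnection of the cyclohexane ring of the hydrindane across C5–C6 and C3a–C7a (octahydroindene numbering: C1 carries the side chain, C3a the angular methyl, C4 bromine, C7 the carbinol). The key step exploits the 1,4-relation of C4 and C7: a methyl ketone (C4=O) is a bis-nucleophile at C3a and C5, while an epoxy mesylate is a bis-electrophile at C7a and C6 that already carries the C7 oxygen. One base treatment of this acyclic precursor closes the cyclopentane and the cyclohexane. The same ketone-plus-epoxy-sulfonate annulation later builds ring A, and both equatorial bromides are derived from the two ketones at the end.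

Key step: step 11

Remarks on the chemistry:
- Ring A is the bromodimethylcyclohexanol ring, numbered C1′ (carbinol), C3′ (gem-dimethyl), C4′ (bromine). TBS = tert-butyldimethylsilyl.
- Assumption: the α-methyl centre of ketones 14–16 is carried as a mixture of epimers, because it becomes an enolate carbon in step 11. Compounds 1, 3, 6, 9, 13 and 22 are taken as commercial.

**Route**

Step 1
Reactants: 1 2-methylenepropane-1,3-diol
Product: 2 2-{[(tert-butyldimethylsilyl)oxy]methyl}prop-2-en-1-ol
Conditions: NaH (1.0 equiv), THF, 0 °C; then TBSCl (1.0 equiv), rt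
Reagents that add atoms: tert-butyldimethylsilyl chloride CC(C)(C)[Si](C)(C)Cl
Why: Monosilylation of a symmetric diol through its sparingly soluble monosodium alkoxide (silyl ether protection) should stop after one hydroxyl; no stereocentre is involved.

Step 2
Reactants: 2 2-{[(TBS)oxy]methyl}prop-2-en-1-ol; 3 triethyl orthoacetate
Product: 4 ethyl 4-{[(TBS)oxy]methyl}pent-4-enoate
Conditions: 3 (5 equiv), EtCO2H (cat.), 140 °C, EtOH distilled off
Reagents that add atoms: none
Why: Johnson–Claisen rearrangement: the mixed ketene acetal of the allylic alcohol rearranges through a chair [3,3] transition state, attaches the two-carbon ester arm at the alkene terminus and regenerates the 1,1-disubstituted alkene; no stereocentre is formed.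

Step 3
Reactants: 4 ethyl 4-{[(TBS)oxy]methyl}pent-4-enoate
Product: 5 4-{[(TBS)oxy]methyl}pent-4-enoic acid
Conditions: LiOH, THF/MeOH/H2O, rt; then 1 M HCl to pH 4, 0 °C
Reagents that add atoms: lithium hydroxide [Li+].[OH-]
Why: Ester saponification under conditions that a primary TBS ether tolerates gives the acid needed for acylation of the auxiliary.

Step 4
Reactants: 5 4-{[(TBS)oxy]methyl}pent-4-enoic acid; 6 (S)-4-benzyloxazolidin-2-one
Product: 8 (S)-4-benzyl-3-(4-{[(TBS)oxy]methyl}pent-4-enoyl)oxazolidin-2-one, via mixed pivalic anhydride 7 (not isolated)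
Conditions: PivCl, Et3N, THF, −20 °C; then 6, LiCl, rt
Reagents that add atoms: none
Why: N-Acylation of the oxazolidinone through the mixed pivalic anhydride (LiCl/Et3N protocol) gives the imide for auxiliary-controlled enolate chemistry.

Step 5
Reactants: 8 the imide; 9 methacrolein
Product: 10 (S)-4-benzyl-3-[(2S,3S)-2-(2-{[(TBS)oxy]methyl}allyl)-3-hydroxy-4-methylpent-4-enoyl]oxazolidin-2-one
Conditions: Bu2BOTf, i-Pr2NEt, CH2Cl2, −78 → 0 °C; 9, −78 → 0 °C; pH 7 buffer/MeOH work-up
Reagents that add atoms: none
Why: Evans syn-aldol reaction: the Z-boron enolate adds to 9 through a chair Zimmerman–Traxler transition state on the enolate face remote from the benzyl group of the dipole-minimised auxiliary, which sets C2 (future C1 of the hydrindane) and the carbinol carbon C3 (future C7a) as the 2S,3S syn pair.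

Step 6
Reactants: 10 the syn aldol adduct
Product: 11 (3S,4R)-6-{[(TBS)oxy]methyl}-4-(hydroxymethyl)-2-methylhepta-1,6-dien-3-ol
Conditions: LiBH4, MeOH (1 equiv), Et2O/THF, 0 °C
Reagents that add atoms: none
Why: Reductive cleavage of the N-acyl oxazolidinone by LiBH4 gives the primary alcohol (future C2) and returns auxiliary 6 without touching the stereocentres.

Step 7
Reactants: 11 the diol
Product: 12 (3S,4S)-6-{[(TBS)oxy]methyl}-4-(iodomethyl)-2-methylhepta-1,6-dien-3-ol
Conditions: I2, PPh3, imidazole, CH2Cl2, 0 °C
Reagents that add atoms: iodine II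
Why: Appel-type iodination (Garegg–Samuelsson conditions) should select the unhindered primary hydroxyl over the hindered secondary allylic one.

Step 8
Reactants: 12 the iodide; 13 3-methylbut-3-en-2-one
Product: 14 (3RS,6S,7S)-6-(2-{[(TBS)oxy]methyl}allyl)-7-hydroxy-3,8-dimethylnon-8-en-2-one
Conditions: Zn dust, CuI (cat.), 13 (3 equiv), EtOH/H2O, sonication, rt
Reagents that add atoms: none
Why: Aqueous zinc–copper mediated conjugate addition of the alkyl iodide to the enone (Luche conditions, a Giese-type radical addition) installs C3, C3a, the angular methyl and the acetyl unit (C4, C5); the new α-centre forms as both epimers, which is harmless because it becomes an enolate carbon in step 11.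

Step 9
Reactants: 14 the hydroxy ketone
Product: 15 (3RS,6S,7S)-6-(2-{[(TBS)oxy]methyl}allyl)-7-hydroxy-3-methyl-7-[(2R)-2-methyloxiran-2-yl]heptan-2-one
Conditions: VO(acac)2 (5 mol %), t-BuOOH (1.1 equiv), CH2Cl2, 0 °C
Reagents that add atoms: tert-butyl hydroperoxide CC(C)(C)OO
Why: Hydroxyl-directed epoxidation of the 2-substituted allylic alcohol, in which allylic 1,2-strain in the vanadate ester should favour the erythro epoxy alcohol and so set the future C7; the silyl-protected allyl arm has no free allylic hydroxyl and should not react.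

Step 10
Reactants: 15 the erythro epoxy alcohol
Product: 16 (1S,2S)-2-(2-{[(TBS)oxy]methyl}allyl)-5-methyl-1-[(2R)-2-methyloxiran-2-yl]-6-oxoheptyl methanesulfonate (C5 epimers)
Conditions: MsCl, Et3N, CH2Cl2, −20 °C
Reagents that add atoms: methanesulfonyl chloride CS(Cl)(=O)=O
Why: Sulfonylation through sulfene turns the secondary hydroxyl into a leaving group with retention, which completes the bis-electrophile (mesylate carbon = C7a, epoxide CH2 = C6).

Step 11
Reactants: 16 the epoxy mesylate
Product: 18 (1S,3aS,7R,7aS)-1-(2-{[(TBS)oxy]methyl}allyl)-7-hydroxy-3a,7-dimethyloctahydro-4H-inden-4-one, via cyclopentyl ketone epoxide 17 (not isolated)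
Conditions: KOtBu (2.5 equiv), t-BuOH/THF (1:4), 0.01 M, 0 → 40 °C
Reagents that add atoms: none
Why: Under equilibrating conditions the more substituted potassium enolate of the methyl ketone (future C3a) displaces the secondary mesylate at the future C7a by a 5-exo-tet SN2 reaction with inversion to give 17, whose only enolisable position, the acetyl methyl (future C5), then opens the 2,2-disubstituted epoxide at its CH2 terminus (future C6) and leaves the oxygen on C7 as the tertiary alkoxide. The closest known reaction type is the intramolecular alkylation of a ketone enolate by a sulfonate followed by an intramolecular enolate–epoxide opening, that is, the two-fold alkylation of a ketone α,α′-bis-nucleophile by an epichlorohydrin-type bis-electrophile. The cyclopentane closes in the 5-exo-tet mode and the cyclohexanone in a 6-(enolendo) closure onto the distal epoxide carbon (endo with respect to the epoxide), the proximal carbon being fully substituted. C7a arises by inversion of the carbinol centre from step 5, C7 is carried over unchanged from the epoxide of step 9, and the new quaternary C3a should be controlled in the first closure by the solvated enolate unit lying anti to the oxiranyl group on C7a (methyl cis to it), which makes the ring fusion trans. The step needs substitution to beat elimination of the mesylate and seven-membered attack on the epoxide, the tertiary enolate to react rather than the methyl enolate, and C- rather than O-alkylation in the second closure; these should be secured by the effective molarity of five-ring formation, by the fact that the methyl enolate could only close seven- or nine-membered rings before the cyclopentane exists, and by the potassium/t-BuOH medium.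

Step 12
Reactants: 18 the hydrindanone
Product: 19 (1S,3aS,7R,7aS)-7-hydroxy-1-[2-(hydroxymethyl)allyl]-3a,7-dimethyloctahydro-4H-inden-4-one
Conditions: Bu4NF, THF, 0 °C → rt
Reagents that add atoms: none
Why: Fluoride-induced desilylation frees the primary allylic alcohol that directs the next epoxidation.

Step 13
Reactants: 19 the allylic alcohol
Product: 20 (1S,3aS,7R,7aS)-7-hydroxy-1-{[(2S)-2-(hydroxymethyl)oxiran-2-yl]methyl}-3a,7-dimethyloctahydro-4H-inden-4-one
Conditions: Ti(OiPr)4, L-(+)-diisopropyl tartrate, t-BuOOH, 4 Å MS, CH2Cl2, −20 °C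
Reagents that add atoms: tert-butyl hydroperoxide CC(C)(C)OO
Why: Sharpless asymmetric epoxidation of the 2-substituted allyl alcohol, in which the L-(+)-tartrate complex should deliver oxygen to one face under reagent control and set the oxirane carbon (future C1′) as S, the existing stereocentres being remote.

Step 14
Reactants: 20 the epoxy alcohol
Product: 21 {(2R)-2-[((1S,3aS,7R,7aS)-7-hydroxy-3a,7-dimethyl-4-oxooctahydro-1H-inden-1-yl)methyl]oxiran-2-yl}methyl 4-methylbenzenesulfonate
Conditions: TsCl, Et3N, DMAP (cat.), CH2Cl2, 0 °C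
Reagents that add atoms: p-toluenesulfonyl chloride Cc1ccc(cc1)S(Cl)(=O)=O
Why: Selective tosylation of the primary hydroxyl (the tertiary alcohol is too hindered) gives the glycidyl-type bis-electrophile for ring A without touching the stereocentre.

Step 15
Reactants: 21 the epoxy tosylate; 22 3-methylbutan-2-one
Product: 25 (1S,3aS,7R,7aS)-7-hydroxy-1-{[(1S)-1-hydroxy-3,3-dimethyl-4-oxocyclohexyl]methyl}-3a,7-dimethyloctahydro-4H-inden-4-one, via hydroxy tosylate 23 (not isolated), via epoxy diketone 24 (not isolated)
Conditions: 22 (4 equiv), LDA (4 equiv), THF, −78 °C; LiClO4, then 21, −78 → 0 °C; then t-BuOH, KOtBu (3 equiv), dilution with THF, 0 → 45 °C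
Reagents that add atoms: none
Why: Second annulation of the step 11 type: the kinetic lithium enolate of 22 (methyl carbon, future C5′) opens the sulfonate-activated epoxide at its CH2 terminus (LiClO4-promoted enolate–epoxide alkylation) to 23, the tertiary alkoxide then closes a new epoxide onto the CH2OTs carbon (Payne-type closure, 24) once excess enolate has been quenched, and the thermodynamic enolate (isopropyl carbon, future C3′) opens it in a six-membered closure, so that the C–O bond from step 13 is never broken and fixes C1′ as S.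

Step 16
Reactants: 25 the diketone diol
Product: 26 bis-hydrazone of 25 (C4=N–NH2 and C4′=N–NH2)
Conditions: N2H4·H2O (excess), Et3N, EtOH, 80 °C
Reagents that add atoms: hydrazine NN
Why: Hydrazone formation at both ketones, each flanked by one quaternary carbon, is the first stage of the Barton-type vinyl halide synthesis.

Step 17
Reactants: 26 the bis-hydrazone
Product: 27 bis(vinyl bromide): 25 with C4(Br)=C5 and C4′(Br)=C5′ in place of the two carbonyl groups
Conditions: N-bromosuccinimide (4.4 equiv), pyridine, CH2Cl2, 0 °C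
Reagents that add atoms: N-bromosuccinimide O=C1CCC(=O)N1Br
Why: Barton-type halogenative oxidation of hydrazones: N-bromination, loss of HBr to the diazoalkane, a second bromination, loss of N2 and of a proton from the only available α-CH2 should give each bromoalkene regiospecifically.

Step 18
Reactants: 27 the bis(vinyl bromide)
Product: 28 (1S,3aS,4S,7R,7aS)-4-bromo-1-{[(1S,4S)-4-bromo-1-hydroxy-3,3-dimethylcyclohexyl]methyl}-3a,7-dimethyloctahydro-1H-inden-7-ol (target)
Conditions: Mn(dpm)3 (20 mol %; dpm = 2,2,6,6-tetramethylheptane-3,5-dionate), PhSiH3, t-BuOOH, i-PrOH, rt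
Reagents that add atoms: none
Why: Double metal-hydride hydrogen-atom-transfer hydrogenation of the bromoalkenes: hydrogen should go first to the unhindered CH carbon, and each α-bromo cyclohexyl radical should then accept hydrogen along the axial trajectory anti to the neighbouring axial methyl, which places both bromines equatorial (4S and 4′S) without C–Br cleavage.

**Compound list**

1 | 2-methylenepropane-1,3-diol | C=C(CO)CO | starting material
2 | 2-{[(tert-butyldimethylsilyl)oxy]methyl}prop-2-en-1-ol | OCC(=C)CO[Si](C)(C)C(C)(C)C | intermediate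
3 | triethyl orthoacetate | CC(OCC)(OCC)OCC | starting material
4 | ethyl 4-{[(TBS)oxy]methyl}pent-4-enoate | CCOC(=O)CCC(=C)CO[Si](C)(C)C(C)(C)C | intermediate
5 | 4-{[(TBS)oxy]methyl}pent-4-enoic acid | OC(=O)CCC(=C)CO[Si](C)(C)C(C)(C)C | intermediate
6 | (S)-4-benzyloxazolidin-2-one | O=C1OC[C@H](Cc2ccccc2)N1 | starting material
7 | mixed anhydride of 5 with pivalic acid | CC(C)(C)C(=O)OC(=O)CCC(=C)CO[Si](C)(C)C(C)(C)C | intermediate (not isolated)
8 | (S)-4-benzyl-3-(4-{[(TBS)oxy]methyl}pent-4-enoyl)oxazolidin-2-one | O=C1OC[C@H](Cc2ccccc2)N1C(=O)CCC(=C)CO[Si](C)(C)C(C)(C)C | intermediate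
9 | methacrolein | CC(=C)C=O | starting material
10 | (S)-4-benzyl-3-[(2S,3S)-2-(2-{[(TBS)oxy]methyl}allyl)-3-hydroxy-4-methylpent-4-enoyl]oxazolidin-2-one | O=C1OC[C@H](Cc2ccccc2)N1C(=O)[C@@H](CC(=C)CO[Si](C)(C)C(C)(C)C)[C@H](O)C(C)=C | intermediate
11 | (3S,4R)-6-{[(TBS)oxy]methyl}-4-(hydroxymethyl)-2-methylhepta-1,6-dien-3-ol | OC[C@@H](CC(=C)CO[Si](C)(C)C(C)(C)C)[C@H](O)C(C)=C | intermediate
12 | (3S,4S)-6-{[(TBS)oxy]methyl}-4-(iodomethyl)-2-methylhepta-1,6-dien-3-ol | IC[C@@H](CC(=C)CO[Si](C)(C)C(C)(C)C)[C@H](O)C(C)=C | intermediate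
13 | 3-methylbut-3-en-2-one | CC(=C)C(C)=O | starting material
14 | (3RS,6S,7S)-6-(2-{[(TBS)oxy]methyl}allyl)-7-hydroxy-3,8-dimethylnon-8-en-2-one | CC(=O)C(C)CC[C@@H](CC(=C)CO[Si](C)(C)C(C)(C)C)[C@H](O)C(C)=C | intermediate
15 | (3RS,6S,7S)-6-(2-{[(TBS)oxy]methyl}allyl)-7-hydroxy-3-methyl-7-[(2R)-2-methyloxiran-2-yl]heptan-2-one | CC(=O)C(C)CC[C@@H](CC(=C)CO[Si](C)(C)C(C)(C)C)[C@H](O)[C@@]1(C)CO1 | intermediate
16 | mesylate of 15 (secondary OH replaced by OSO2CH3, same configuration) | CC(=O)C(C)CC[C@@H](CC(=C)CO[Si](C)(C)C(C)(C)C)[C@H](OS(C)(=O)=O)[C@@]1(C)CO1 | intermediate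
17 | 1-[(1S,2S,3S)-3-(2-{[(TBS)oxy]methyl}allyl)-1-methyl-2-[(2S)-2-methyloxiran-2-yl]cyclopentyl]ethan-1-one (acetyl trans to oxiranyl, oxiranyl trans to the allyl arm) | CC(=O)[C@@]1(C)CC[C@@H](CC(=C)CO[Si](C)(C)C(C)(C)C)[C@@H]1[C@@]2(C)CO2 | intermediate (not isolated)
18 | (1S,3aS,7R,7aS)-1-(2-{[(TBS)oxy]methyl}allyl)-7-hydroxy-3a,7-dimethyloctahydro-4H-inden-4-one | CC(C)(C)[Si](C)(C)OCC(=C)C[C@@H]2CC[C@]3(C)C(=O)CC[C@@](C)(O)[C@@H]23 | intermediate
19 | (1S,3aS,7R,7aS)-7-hydroxy-1-[2-(hydroxymethyl)allyl]-3a,7-dimethyloctahydro-4H-inden-4-one | OCC(=C)C[C@@H]2CC[C@]3(C)C(=O)CC[C@@](C)(O)[C@@H]23 | intermediate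
20 | (1S,3aS,7R,7aS)-7-hydroxy-1-{[(2S)-2-(hydroxymethyl)oxiran-2-yl]methyl}-3a,7-dimethyloctahydro-4H-inden-4-one | OC[C@@]4(C[C@@H]2CC[C@]3(C)C(=O)CC[C@@](C)(O)[C@@H]23)CO4 | intermediate
21 | tosylate of 20 at the primary hydroxyl | Cc1ccc(cc1)S(=O)(=O)OC[C@@]4(C[C@@H]2CC[C@]3(C)C(=O)CC[C@@](C)(O)[C@@H]23)CO4 | intermediate
22 | 3-methylbutan-2-one | CC(C)C(C)=O | starting material
23 | hydroxy tosylate: 21 with the epoxide opened at CH2 by the methyl carbon of 22 (tertiary OH, CH2OTs retained) | CC(C)C(=O)CC[C@@](O)(COS(=O)(=O)c1ccc(C)cc1)C[C@@H]2CC[C@]3(C)C(=O)CC[C@@](C)(O)[C@@H]23 | intermediate (not isolated)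
24 | epoxy diketone: 23 after closure of the alkoxide onto the CH2OTs carbon | CC(C)C(=O)CC[C@]4(C[C@@H]2CC[C@]3(C)C(=O)CC[C@@](C)(O)[C@@H]23)CO4 | intermediate (not isolated)
25 | (1S,3aS,7R,7aS)-7-hydroxy-1-{[(1S)-1-hydroxy-3,3-dimethyl-4-oxocyclohexyl]methyl}-3a,7-dimethyloctahydro-4H-inden-4-one | CC1(C)C[C@@](O)(C[C@@H]2CC[C@]3(C)C(=O)CC[C@@](C)(O)[C@@H]23)CCC1=O | intermediate
26 | bis-hydrazone of 25 | CC1(C)C[C@@](O)(C[C@@H]2CC[C@]3(C)C(=NN)CC[C@@](C)(O)[C@@H]23)CCC1=NN | intermediate
27 | bis(vinyl bromide) with C4(Br)=C5 and C4′(Br)=C5′, other centres as in 25 | CC1(C)C[C@@](O)(C[C@@H]2CC[C@]3(C)C(Br)=CC[C@@](C)(O)[C@@H]23)CC=C1Br | intermediate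
28 | (1S,3aS,4S,7R,7aS)-4-bromo-1-{[(1S,4S)-4-bromo-1-hydroxy-3,3-dimethylcyclohexyl]methyl}-3a,7-dimethyloctahydro-1H-inden-7-ol | CC1(C)C[C@@](O)(C[C@@H]2CC[C@]3(C)[C@@H](Br)CC[C@@](C)(O)[C@@H]23)CC[C@@H]1Br | target

**Step count and risks**

Total step count: 18. Longest linear sequence: 18 steps (from 1).

The three steps most likely to fail:

1. Step 11 (key step). What may go wrong: base-induced elimination of the secondary mesylate, a slow seven-membered attack of the enolate on the epoxide, or closure with the acetyl group cis to the oxirane, each draining material before the second ring forms. The fallback sets out from 8 and returns at 17, which goes on to 18 as in step 11; it changes the first ring closure from a sulfonate displacement into an epoxide opening. Imide 8 is alkylated (NaHMDS, allyl iodide, THF, −78 °C; the allyl group should enter anti to the benzyl group of the chelated Z-enolate) to α-allyl imide F1, in which the imide carbon is the future C7a. LiBH4 should give alcohol F2, and Dess–Martin oxidation aldehyde F3. Still–Gennari olefination (methyl 2-[bis(2,2,2-trifluoroethoxy)phosphoryl]propanoate, KHMDS, 18-crown-6) should give Z-enoate F4, and i-Bu2AlH reduction Z-allylic alcohol F5. Sharpless epoxidation with Ti(OiPr)4 and D-(−)-diisopropyl tartrate should give epoxy alcohol F6, and TsCl/Et3N epoxy tosylate F7. Cross-metathesis of the allyl group with 13 (second-generation Hoveyda–Grubbs catalyst) should give enone F8, and conjugate reduction with [(Ph3P)CuH]6 ketone F9. With KOtBu the C3a enolate should open the trisubstituted epoxide at its CH carbon (5-exo, inversion; there is no leaving group to eliminate and no second electrophilic carbon within reach of a small ring). The C7 alkoxide then closes onto the CH2OTs carbon, and the terminal epoxide so formed is 17.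

2. Step 15. What may go wrong: proton exchange between the reagent enolate and the ring ketone or tertiary alcohol of 21, and a second intermolecular epoxide opening by excess enolate before the ring closes. The fallback sets out from 21 and returns at 25; it removes the acidic sites before the annulation. LiHMDS (2.2 equiv) with Me3SiCl as internal quench at −78 °C should convert 21 into bis-silyl derivative F10 (silyl enol ether across C4–C5, silyl ether on the C7 oxygen). F10 is then treated with only 1.1 equiv of the lithium enolate of 22 and LiClO4, followed by KOtBu/t-BuOH as in step 15. Dilute aqueous HCl in the work-up should remove both silyl groups and give 25.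

3. Step 18. What may go wrong: loss of bromine when hydrogen-atom transfer occurs at the bromine-bearing carbon and the β-bromo radical fragments, or hydrogen delivery from the equatorial side giving axial bromides. The fallback sets out from 26 and returns at 28; it avoids the alkenes and the metal hydride. Bis-hydrazone 26 is oxidised with CuBr2/Et3N in MeOH to bis(geminal dibromide) F11. One bromine per carbon is then removed with Bu3SnH (2.1 equiv), Et3B/O2, toluene, −78 °C. The α-bromo radicals are the same as in step 18 and should again accept hydrogen axially.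

**Further compounds**

F1 | step 11 | (S)-4-benzyl-3-[(2S)-2-allyl-4-{[(TBS)oxy]methyl}pent-4-enoyl]oxazolidin-2-one | O=C1OC[C@H](Cc2ccccc2)N1C(=O)[C@@H](CC=C)CC(=C)CO[Si](C)(C)C(C)(C)C
F2 | step 11 | (2S)-2-allyl-4-{[(TBS)oxy]methyl}pent-4-en-1-ol | OC[C@@H](CC=C)CC(=C)CO[Si](C)(C)C(C)(C)C
F3 | step 11 | (2S)-2-allyl-4-{[(TBS)oxy]methyl}pent-4-enal | O=C[C@@H](CC=C)CC(=C)CO[Si](C)(C)C(C)(C)C
F4 | step 11 | methyl (2Z,4S)-4-allyl-2-methyl-6-{[(TBS)oxy]methyl}hepta-2,6-dienoate | COC(=O)/C(C)=C\[C@@H](CC=C)CC(=C)CO[Si](C)(C)C(C)(C)C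
F5 | step 11 | (2Z,4S)-4-allyl-2-methyl-6-{[(TBS)oxy]methyl}hepta-2,6-dien-1-ol | OC/C(C)=C\[C@@H](CC=C)CC(=C)CO[Si](C)(C)C(C)(C)C
F6 | step 11 | [(2R,3S)-2-methyl-3-[(4S)-2-{[(TBS)oxy]methyl}hepta-1,6-dien-4-yl]oxiran-2-yl]methanol | OC[C@@]1(C)O[C@H]1[C@@H](CC=C)CC(=C)CO[Si](C)(C)C(C)(C)C
F7 | step 11 | tosylate of F6 at the primary hydroxyl | Cc1ccc(cc1)S(=O)(=O)OC[C@@]1(C)O[C@H]1[C@@H](CC=C)CC(=C)CO[Si](C)(C)C(C)(C)C
F8 | step 11 | (E)-enone: F7 with the allyl group converted into CH2CH=C(CH3)C(=O)CH3 | Cc1ccc(cc1)S(=O)(=O)OC[C@@]1(C)O[C@H]1[C@@H](C/C=C(\C)C(C)=O)CC(=C)CO[Si](C)(C)C(C)(C)C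
F9 | step 11 | saturated ketone: F8 with the enone C=C reduced (α-methyl epimers) | Cc1ccc(cc1)S(=O)(=O)OC[C@@]1(C)O[C@H]1[C@@H](CCC(C)C(C)=O)CC(=C)CO[Si](C)(C)C(C)(C)C
F10 | step 15 | bis(trimethylsilyl) derivative of 21 (C4–C5 silyl enol ether, C7 silyl ether) | Cc1ccc(cc1)S(=O)(=O)OC[C@@]4(C[C@@H]2CC[C@]3(C)C(O[Si](C)(C)C)=CC[C@@](C)(O[Si](C)(C)C)[C@@H]23)CO4
F11 | step 18 | bis(geminal dibromide): 25 with CBr2 at C4 and at C4′ in place of the carbonyl groups | CC1(C)C[C@@](O)(C[C@@H]2CC[C@]3(C)C(Br)(Br)CC[C@@](C)(O)[C@@H]23)CCC1(Br)Br
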